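A direct plan would attach a 3-methylbuta-1,3-dienyl group to bromophenol A1 by Suzuki coupling to give dienylphenol A2, epoxidise its styrenyl bond with a chiral dioxirane and let the phenoxide open vinyl epoxide A3 to the trans-dihydrobenzofuranol A4. It would then reduce the ketone, acylate both hydroxyl groups to A5 and oxidise the isopropenyl methyl group with SeO2.
Its weakest steps would be:
- the epoxidation/ring closure on the free dienylphenol: an untested tandem on an oxidant-sensitive substrate, in which a 5-endo epoxide opening would have to beat 1,4-opening and which alone would carry the enantiopurity;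
- the final allylic oxidation: it would have to stop at the enal beside two tiglates that have allylic methyl groups of their own, at the most costly stage;
- making and handling A2: an electron-rich dienylphenol would be prone to cyclise or polymerise under acid or heat.

The new route reads C2–Cα(=CH2)–CH2O as dihydroxyacetone whose carbonyl carbon is methylenated, and C3 as an aldol acceptor carbon. An (S)-proline-catalysed anti-aldol between the dihydroxyacetone acetonide and 5-bromo-2-fluorobenzaldehyde forms the C2–C3 bond, sets both ring stereocentres and brings in all three acrolein carbons with oxygen already on the future aldehyde carbon. The furan ring is then closed at the other end, C7a–O1, by nucleophilic aromatic substitution, made possible because the C5 acetyl group is para to C7a. No dienylphenol, no epoxide opening and no allylic C–H oxidation occur.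

Key step: step 1

Remark: ring atoms are numbered as in 2,3-dihydro-1-benzofuran (O1, C2, C3, C3a, C4–C7, C7a), Cα is the acrolein carbon bonded to C2, and compounds 1, 2, 6 and 12 are assumed to be purchased.

Step 1
Reactants: 1 5-bromo-2-fluorobenzaldehyde; 2 2,2-dimethyl-1,3-dioxan-5-one
Product: 3 (4S)-4-[(S)-(5-bromo-2-fluorophenyl)(hydroxy)methyl]-2,2-dimethyl-1,3-dioxan-5-one
Conditions: 1 (1.0 equiv), 2 (1.5 equiv), (S)-proline (30 mol %), DMF, 4 °C, 3–5 d
Reagents that add atoms: none
Why: Enamine catalysis: (S)-proline condenses with ketone 2 to an enamine that adds to the formyl group of 1 through a chair-like transition state in which the carboxylic acid hydrogen-bonds the aldehyde oxygen, and hydrolysis releases 3 and the catalyst. The closest known reaction type is the proline-catalysed anti-aldol of 2,2-dimethyl-1,3-dioxan-5-one with aldehydes used to assemble protected ketoses. The step closes no ring; it forms the C2–C3 bond, and the furan ring is closed only in step 5 at C7a–O1. The stereocentre that becomes C2 (4S in 3) is set by the enamine face turned toward the carboxylic acid of the (S)-catalyst, and the one that becomes C3 (1'S in 3) by the aryl group taking the pseudo-equatorial position of that transition state, the same sense that gives (2S,1'R) anti-aldols from cyclohexanone (the descriptor at C1' differs only because of the ring oxygen). The step needs anti over syn, one enantiomer and cross- over self-aldol: the ring of 2 allows only the E enamine, aldehyde 1 has no α-hydrogen, and its ortho fluorine makes it a reactive acceptor.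

Step 2
Reactants: 3 (4S)-4-[(S)-(5-bromo-2-fluorophenyl)(hydroxy)methyl]-2,2-dimethyl-1,3-dioxan-5-one
Product: 4 (4S)-4-[(S)-(5-bromo-2-fluorophenyl)(triethylsilyloxy)methyl]-2,2-dimethyl-1,3-dioxan-5-one
Conditions: Et3SiOTf (1.1 equiv), 2,6-lutidine (1.5 equiv), CH2Cl2, −78 °C, 1 h
Reagents that add atoms: triethylsilyl trifluoromethanesulfonate, CC[Si](CC)(CC)OS(=O)(=O)C(F)(F)F
Why: O-silylation of the aldol hydroxyl at low temperature with a hindered base should block retro-aldol cleavage in the next step and touches neither stereocentre.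

Step 3
Reactants: 4 (4S)-4-[(S)-(5-bromo-2-fluorophenyl)(triethylsilyloxy)methyl]-2,2-dimethyl-1,3-dioxan-5-one
Product: 5 triethyl{(S)-(5-bromo-2-fluorophenyl)[(4R)-2,2-dimethyl-5-methylidene-1,3-dioxan-4-yl]methoxy}silane
Conditions: Cp2TiMe2 (2.5 equiv), toluene, 70 °C, dark, 16 h
Reagents that add atoms: bis(cyclopentadienyl)dimethyltitanium (Cp2TiMe2), [CH3-].[CH3-].[Ti+4].c1cc[cH-]c1.c1cc[cH-]c1
Why: Petasis methylenation, in which the titanium methylidene formed on heating converts the ketone into the exocyclic alkene through an oxatitanacyclobutane under non-basic conditions, so that the enolisable centre beside the carbonyl (future C2) should not epimerise, the β-silyloxy group should not be eliminated, and the aryl halides, acetal and silyl ether stay inert (the descriptor at C4 changes from S to R by priority only).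

Step 4
Reactants: 5 triethyl{(S)-(5-bromo-2-fluorophenyl)[(4R)-2,2-dimethyl-5-methylidene-1,3-dioxan-4-yl]methoxy}silane; 6 tributyl(1-ethoxyethenyl)stannane
Product: 8 1-{4-fluoro-3-[(1S,2R)-1,2-dihydroxy-3-(hydroxymethyl)but-3-en-1-yl]phenyl}ethan-1-one, via 1-ethoxyvinylarene 7 (not isolated)
Conditions: 6 (1.3 equiv), PdCl2(PPh3)2 (5 mol %), toluene, 100 °C, 8 h; then 1 M aq. HCl–THF–MeOH, 23 °C, 4 h; aq. KF work-up
Reagents that add atoms: tributyl(1-ethoxyethenyl)stannane (6), C=C(OCC)[Sn](CCCC)(CCCC)CCCC; water, O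
Why: Stille coupling at the aryl bromide (the C–F bond does not undergo oxidative addition) brings in the acetyl group as its enol ether, and one aqueous acid treatment then hydrolyses the enol ether to the methyl ketone and removes the acetonide and the triethylsilyl group, no bond at C2 or C3 being broken.

Step 5
Reactants: 8 1-{4-fluoro-3-[(1S,2R)-1,2-dihydroxy-3-(hydroxymethyl)but-3-en-1-yl]phenyl}ethan-1-one
Product: 9 1-[(2R,3S)-3-hydroxy-2-(3-hydroxyprop-1-en-2-yl)-2,3-dihydro-1-benzofuran-5-yl]ethan-1-one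
Conditions: KOtBu (1.2 equiv), THF (0.02 M), 0 → 23 °C, 3 h; aq. NH4Cl quench
Reagents that add atoms: none
Why: Intramolecular nucleophilic aromatic substitution (addition–elimination through a Meisenheimer intermediate stabilised by the para acetyl group), in which only the C2 alkoxide can reach C7a through a five-membered transition state (the C3 alkoxide would give a four-membered and the primary alkoxide a seven-membered ring), and since no bond at C2 or C3 is broken the anti diol should map onto the trans-2,3-disubstituted ring.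

Step 6
Reactants: 9 1-[(2R,3S)-3-hydroxy-2-(3-hydroxyprop-1-en-2-yl)-2,3-dihydro-1-benzofuran-5-yl]ethan-1-one
Product: 10 (2R,3S)-5-[(1R)-1-hydroxyethyl]-2-(3-hydroxyprop-1-en-2-yl)-2,3-dihydro-1-benzofuran-3-ol
Conditions: RuCl[(R,R)-TsDPEN](p-cymene) (1 mol %), HCO2H–Et3N 5:2 (5 equiv HCO2H), DMF, 30 °C, 16 h
Reagents that add atoms: none
Why: Noyori–Ikariya asymmetric transfer hydrogenation of the aryl methyl ketone, in which the (R,R) catalyst should give the (R)-1-arylethanol under catalyst control while the outer-sphere ruthenium hydride leaves the 1,1-disubstituted alkene and both hydroxyl groups untouched.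

Step 7
Reactants: 10 (2R,3S)-5-[(1R)-1-hydroxyethyl]-2-(3-hydroxyprop-1-en-2-yl)-2,3-dihydro-1-benzofuran-3-ol
Product: 11 2-{(2R,3S)-3-hydroxy-5-[(1R)-1-hydroxyethyl]-2,3-dihydro-1-benzofuran-2-yl}prop-2-enal
Conditions: [Cu(MeCN)4]OTf (5 mol %), 2,2'-bipyridine (5 mol %), TEMPO (5 mol %), N-methylimidazole (10 mol %), MeCN, air, 23 °C, 3 h
Reagents that add atoms: none
Why: Copper/TEMPO aerobic alcohol oxidation, which for steric reasons should oxidise the primary allylic alcohol to the 2-substituted acrolein much faster than the two secondary benzylic alcohols and does not go on to the acid, while the trans arrangement at C2/C3 prevents lactol formation and no stereocentre is touched.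

Step 8
Reactants: 11 2-{(2R,3S)-3-hydroxy-5-[(1R)-1-hydroxyethyl]-2,3-dihydro-1-benzofuran-2-yl}prop-2-enal; 12 tigloyl chloride
Product: 13 (1R)-1-[(2R,3S)-3-{[(2E)-2-methylbut-2-enoyl]oxy}-2-(3-oxoprop-1-en-2-yl)-2,3-dihydro-1-benzofuran-5-yl]ethyl (2E)-2-methylbut-2-enoate (CNP0292799.1)
Conditions: 12 (3.0 equiv), pyridine (6 equiv), 4-(dimethylamino)pyridine (10 mol %), CH2Cl2, 0 → 23 °C, 8 h
Reagents that add atoms: tigloyl chloride (12), C/C=C(\C)C(=O)Cl
Why: Nucleophile-catalysed O-acylation of both secondary alcohols breaks no bond at a carbinol carbon, so all three stereocentres are retained, pyridine instead of a trialkylamine avoids deconjugation of the acid chloride through a vinylketene, and C2–H is not acidified by the cross-conjugated aldehyde, so elimination to the benzofuran is not expected.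

Compound list
1 | 5-bromo-2-fluorobenzaldehyde | O=Cc1cc(Br)ccc1F | starting material
2 | 2,2-dimethyl-1,3-dioxan-5-one | CC1(C)OCC(=O)CO1 | starting material
3 | (4S)-4-[(S)-(5-bromo-2-fluorophenyl)(hydroxy)methyl]-2,2-dimethyl-1,3-dioxan-5-one | CC1(C)OCC(=O)[C@@H](O1)[C@@H](O)c1cc(Br)ccc1F | intermediate
4 | (4S)-4-[(S)-(5-bromo-2-fluorophenyl)(triethylsilyloxy)methyl]-2,2-dimethyl-1,3-dioxan-5-one | CC1(C)OCC(=O)[C@@H](O1)[C@@H](O[Si](CC)(CC)CC)c1cc(Br)ccc1F | intermediate
5 | triethyl{(S)-(5-bromo-2-fluorophenyl)[(4R)-2,2-dimethyl-5-methylidene-1,3-dioxan-4-yl]methoxy}silane | CC1(C)OCC(=C)[C@@H](O1)[C@@H](O[Si](CC)(CC)CC)c1cc(Br)ccc1F | intermediate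
6 | tributyl(1-ethoxyethenyl)stannane | C=C(OCC)[Sn](CCCC)(CCCC)CCCC | starting material
7 | triethyl{(S)-[5-(1-ethoxyethenyl)-2-fluorophenyl][(4R)-2,2-dimethyl-5-methylidene-1,3-dioxan-4-yl]methoxy}silane | CC1(C)OCC(=C)[C@@H](O1)[C@@H](O[Si](CC)(CC)CC)c1cc(C(=C)OCC)ccc1F | intermediate
8 | 1-{4-fluoro-3-[(1S,2R)-1,2-dihydroxy-3-(hydroxymethyl)but-3-en-1-yl]phenyl}ethan-1-one | OCC(=C)[C@@H](O)[C@@H](O)c1cc(C(C)=O)ccc1F | intermediate
9 | 1-[(2R,3S)-3-hydroxy-2-(3-hydroxyprop-1-en-2-yl)-2,3-dihydro-1-benzofuran-5-yl]ethan-1-one | OCC(=C)[C@H]1Oc2ccc(C(C)=O)cc2[C@@H]1O | intermediate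
10 | (2R,3S)-5-[(1R)-1-hydroxyethyl]-2-(3-hydroxyprop-1-en-2-yl)-2,3-dihydro-1-benzofuran-3-ol | OCC(=C)[C@H]1Oc2ccc([C@@H](C)O)cc2[C@@H]1O | intermediate
11 | 2-{(2R,3S)-3-hydroxy-5-[(1R)-1-hydroxyethyl]-2,3-dihydro-1-benzofuran-2-yl}prop-2-enal | O=CC(=C)[C@H]1Oc2ccc([C@@H](C)O)cc2[C@@H]1O | intermediate
12 | tigloyl chloride, (2E)-2-methylbut-2-enoyl chloride | C/C=C(\C)C(=O)Cl | starting material
13 | (1R)-1-[(2R,3S)-3-{[(2E)-2-methylbut-2-enoyl]oxy}-2-(3-oxoprop-1-en-2-yl)-2,3-dihydro-1-benzofuran-5-yl]ethyl (2E)-2-methylbut-2-enoate (CNP0292799.1) | C=C(C=O)[C@H]1Oc2ccc([C@@H](C)OC(=O)/C(C)=C/C)cc2[C@@H]1OC(=O)/C(C)=C/C | target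

Total step count: 8. Longest linear sequence: 8 steps (from 1 or 2).

Steps most likely to fail

Step 1. The aldol could show poor anti/syn or facial selectivity with an aromatic acceptor, or the catalyst could be consumed by substitution of the activated fluorine. Auxiliary control would then replace catalyst control. Setting out from 2, the ketone would be condensed with (S)-1-amino-2-(methoxymethyl)pyrrolidine to the SAMP hydrazone F1. Lithiation of F1 (t-BuLi, THF, −78 °C) and addition to aldehyde 1 would give the hydroxy hydrazone F2, and two-phase cleavage with aqueous oxalic acid would return to the route at 3.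

Step 5. Ring closure could go through the primary alkoxide to a seven-membered ring, substitution could become intermolecular, or displacement could be slow because acetyl is only a moderate activator. The competing nucleophile would be removed first. Setting out from 8, the primary hydroxyl would be silylated selectively (t-BuPh2SiCl, imidazole, CH2Cl2, 0 °C) to the silyl ether F3. F3 could then be cyclised with a stronger base (KN(SiMe3)2, THF, 0 °C) to the dihydrobenzofuran F4, and Bu4NF buffered with AcOH would return to the route at 9.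

Step 8. The α-substituted enal could be lost by amine addition or polymerisation during the double acylation, or step 7 could over-oxidise a benzylic alcohol. The aldehyde would then be unveiled last. Setting out from 10 and omitting step 7, the primary hydroxyl would be silylated (t-BuMe2SiCl, imidazole, CH2Cl2, 0 °C) to the silyl ether F5. Both secondary hydroxyls would be acylated with 12 (pyridine, 4-(dimethylamino)pyridine) to the bis-tiglate F6, and HF·pyridine in THF would free the allylic alcohol F7. MnO2 in CH2Cl2 would then oxidise F7 under neutral conditions and rejoin the route at 13.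

Further compounds
F1 | step 1 | (2S)-N-(2,2-dimethyl-1,3-dioxan-5-ylidene)-2-(methoxymethyl)pyrrolidin-1-amine | COC[C@@H]1CCCN1N=C1COC(C)(C)OC1
F2 | step 1 | (S)-(5-bromo-2-fluorophenyl)[(4R)-5-{[(2S)-2-(methoxymethyl)pyrrolidin-1-yl]imino}-2,2-dimethyl-1,3-dioxan-4-yl]methanol | COC[C@@H]1CCCN1N=C1COC(C)(C)O[C@H]1[C@@H](O)c1cc(Br)ccc1F
F3 | step 5 | 1-{3-[(1S,2R)-3-({[tert-butyl(diphenyl)silyl]oxy}methyl)-1,2-dihydroxybut-3-en-1-yl]-4-fluorophenyl}ethan-1-one | CC(C)(C)[Si](OCC(=C)[C@@H](O)[C@@H](O)c1cc(C(C)=O)ccc1F)(c1ccccc1)c1ccccc1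
F4 | step 5 | 1-[(2R,3S)-2-(3-{[tert-butyl(diphenyl)silyl]oxy}prop-1-en-2-yl)-3-hydroxy-2,3-dihydro-1-benzofuran-5-yl]ethan-1-one | CC(C)(C)[Si](OCC(=C)[C@H]1Oc2ccc(C(C)=O)cc2[C@@H]1O)(c1ccccc1)c1ccccc1
F5 | step 8 | (2R,3S)-2-(3-{[tert-butyl(dimethyl)silyl]oxy}prop-1-en-2-yl)-5-[(1R)-1-hydroxyethyl]-2,3-dihydro-1-benzofuran-3-ol | CC(C)(C)[Si](C)(C)OCC(=C)[C@H]1Oc2ccc([C@@H](C)O)cc2[C@@H]1O
F6 | step 8 | (1R)-1-[(2R,3S)-2-(3-{[tert-butyl(dimethyl)silyl]oxy}prop-1-en-2-yl)-3-{[(2E)-2-methylbut-2-enoyl]oxy}-2,3-dihydro-1-benzofuran-5-yl]ethyl (2E)-2-methylbut-2-enoate | CC(C)(C)[Si](C)(C)OCC(=C)[C@H]1Oc2ccc([C@@H](C)OC(=O)/C(C)=C/C)cc2[C@@H]1OC(=O)/C(C)=C/C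
F7 | step 8 | (1R)-1-[(2R,3S)-2-(3-hydroxyprop-1-en-2-yl)-3-{[(2E)-2-methylbut-2-enoyl]oxy}-2,3-dihydro-1-benzofuran-5-yl]ethyl (2E)-2-methylbut-2-enoate | OCC(=C)[C@H]1Oc2ccc([C@@H](C)OC(=O)/C(C)=C/C)cc2[C@@H]1OC(=O)/C(C)=C/C
A1 | direct plan | 1-(3-bromo-4-hydroxyphenyl)ethan-1-one | CC(=O)c1ccc(O)c(Br)c1
A2 | direct plan | 1-{4-hydroxy-3-[(1E)-3-methylbuta-1,3-dien-1-yl]phenyl}ethan-1-one | C=C(C)/C=C/c1cc(C(C)=O)ccc1O
A3 | direct plan | 1-{4-hydroxy-3-[(2S,3S)-3-(prop-1-en-2-yl)oxiran-2-yl]phenyl}ethan-1-one | C=C(C)[C@@H]1O[C@H]1c2cc(C(C)=O)ccc2O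
A4 | direct plan | 1-[(2R,3S)-3-hydroxy-2-(prop-1-en-2-yl)-2,3-dihydro-1-benzofuran-5-yl]ethan-1-one | C=C(C)[C@H]1Oc2ccc(C(C)=O)cc2[C@@H]1O
A5 | direct plan | (1R)-1-[(2R,3S)-3-{[(2E)-2-methylbut-2-enoyl]oxy}-2-(prop-1-en-2-yl)-2,3-dihydro-1-benzofuran-5-yl]ethyl (2E)-2-methylbut-2-enoate | C=C(C)[C@H]1Oc2ccc([C@@H](C)OC(=O)/C(C)=C/C)cc2[C@@H]1OC(=O)/C(C)=C/C
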